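**Plan**
- Retrosynthesis: the C1 carbonyl is first masked as an ethyl dienol ether; the ring is then cut at C2=C3 and at C5–C6 in one [3+3] disconnection, and the enone fragment is cut at C3–C4 into an acyl unit and a vinyl unit.
- Enabling feature: in the single six-membered ring the C1 carbonyl is flanked by C2 and C6, the two α-carbons of one acetone unit (a 1,3-dinucleophile). C3 (ketone oxidation level) and C5 (its β-position) are the two electrophilic ends of nonadecyl vinyl ketone, so C1 and C3 stand in a latent 1,5-dicarbonyl relationship across C6–C5–C4.
- Forward: icosanoic acid is converted via its Weinreb amide into the vinyl ketone (chain joined to C4–C5); a 2-ethoxyallylidene phosphorane is made separately from acetonylidenetriphenylphosphorane.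
- The only ring arises in step 4 by Michael addition (C6–C5) followed by intramolecular Wittig olefination (C2=C3); acid hydrolysis then reveals the enone.
- Stereochemistry: the target has no stereocentre; the one alkene lies in the ring, and its position is fixed by the phosphorus-bearing carbon.

Key step: step 4

Assumption: the side chain is unbranched nonadecyl (19 carbons), so the target is achiral 3-nonadecylcyclohex-2-en-1-one. Ring numbering used throughout: C1 carbonyl, C2 vinylic CH, C3 chain-bearing carbon, C4–C6 methylenes.

**Step 1**
Reactants: 1 icosanoic acid
Product: 3 N-methoxy-N-methylicosanamide, via N-icosanoylimidazole 2 (not isolated)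
Conditions: CDI, THF, 40 °C; then MeNHOMe·HCl, rt
Reagents that add atoms: N,O-dimethylhydroxylamine hydrochloride, CNOC.Cl (1,1'-carbonyldiimidazole, O=C(n1ccnc1)n1ccnc1, leaves its imidazolyl group only in intermediate 2)
Why: Weinreb amide synthesis through the acyl imidazolide, a mild activation that an unfunctionalised fatty acid should tolerate without side reactions; no stereocentre is involved.

**Step 2**
Reactants: 3 N-methoxy-N-methylicosanamide; 4 vinylmagnesium bromide
Product: 6 docos-1-en-3-one, via chelated magnesium adduct 5 (not isolated)
Conditions: CH2=CHMgBr, THF, 0 °C; inverse quench into cold 1 M HCl; product kept cold and used promptly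
Reagents that add atoms: none
Why: Weinreb ketone synthesis, in which the chelated tetrahedral adduct 5 should persist until the quench and so prevent double addition, while the acidic inverse quench protonates the released amine so that it cannot add to the new enone.

**Step 3**
Reactants: 7 1-(triphenylphosphoranylidene)propan-2-one
Product: 8 [(Z)-2-ethoxyprop-1-en-1-yl]triphenylphosphonium tetrafluoroborate
Conditions: Et3OBF4, CH2Cl2, 0 °C to rt; precipitation with Et2O under dry conditions
Reagents that add atoms: triethyloxonium tetrafluoroborate, CC[O+](CC)CC.F[B-](F)(F)F
Why: O-alkylation of an acyl-stabilised ylide by a hard oxonium electrophile, which should ethylate the enolate-like oxygen to give the enol ether phosphonium salt (Z expected from the cisoid ylide; either geometry leads to the same ylide in step 4).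

**Step 4**
Reactants: 8 [(Z)-2-ethoxyprop-1-en-1-yl]triphenylphosphonium tetrafluoroborate; 6 docos-1-en-3-one
Product: 11 3-ethoxy-1-nonadecylcyclohexa-1,3-diene, via allylidene ylide 9 (not isolated), via keto ylide 10 (not isolated)
Conditions: NaN(SiMe3)2 (0.95 equiv per 8), THF, −78 to 0 °C; 6 (0.8 equiv) added dropwise at −78 °C; warm to rt, then 65 °C; non-acidic work-up (pentane, filtration through basic alumina)
Reagents that add atoms: none
Why: Deprotonation of 8 at its methyl group gives the allylic ylide 9, whose terminal CH2 (future C6) adds in Michael fashion to the unsubstituted β-carbon of 6 (future C5); proton transfer from the new allylic CH2 to the enolate gives ylide 10, whose phosphorus-bearing carbon (future C2) attacks the ketone carbon (future C3), and the oxaphosphetane collapses to the C2=C3 alkene with loss of Ph3P=O. The closest known reaction type is the Michael addition–intramolecular Wittig cyclohexenone annulation of 2-alkoxyallylidene phosphoranes with α,β-unsaturated ketones, a phosphorus-based counterpart of the Robinson annulation. The single six-membered ring closes by 6-exo-trig attack of the ylide carbon on the C3 carbonyl, the allylic ylide double bond lying inside the forming ring. No stereocentre is formed, and the ring enforces the cis geometry of both alkenes. The step needs attack through the terminal carbon of the ylide in the 1,4-sense, which the bulky Ph3P-bearing carbon and the unhindered CH2 terminus of the vinyl ketone should favour, and it needs the alkene to form at C2=C3 and not through the first chain methylene as in a diketone aldol, which is secured because only the phosphorus-bearing carbon can olefinate. Oligomerisation of the enone should be held down by adding 6 slowly to a slight excess of ylide that contains no free amide base.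

**Step 5**
Reactants: 11 3-ethoxy-1-nonadecylcyclohexa-1,3-diene
Product: 12 3-nonadecylcyclohex-2-en-1-one
Conditions: 1 M HCl, THF, rt
Reagents that add atoms: water, O
Why: Acid hydrolysis of a dienol ether, in which protonation at the terminal C6, attack of water on the conjugated oxocarbenium ion at C1 and loss of ethanol should give the conjugated enone directly, any β,γ-isomer equilibrating into conjugation under the same acid.

**Compound list**
1 | icosanoic acid (arachidic acid) | CCCCCCCCCCCCCCCCCCCC(=O)O | starting material
2 | 1-(1H-imidazol-1-yl)icosan-1-one (N-icosanoylimidazole) | CCCCCCCCCCCCCCCCCCCC(=O)n1ccnc1 | intermediate (not isolated)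
3 | N-methoxy-N-methylicosanamide | CCCCCCCCCCCCCCCCCCCC(=O)N(C)OC | intermediate
4 | vinylmagnesium bromide | C=C[Mg]Br | starting material
5 | bromomagnesium 3-[methoxy(methyl)amino]docos-1-en-3-olate, racemic chelated tetrahedral adduct | CCCCCCCCCCCCCCCCCCCC(O[Mg]Br)(C=C)N(C)OC | intermediate (not isolated)
6 | docos-1-en-3-one (nonadecyl vinyl ketone) | CCCCCCCCCCCCCCCCCCCC(=O)C=C | intermediate
7 | 1-(triphenylphosphoranylidene)propan-2-one | CC(=O)C=P(c1ccccc1)(c1ccccc1)c1ccccc1 | starting material
8 | [(Z)-2-ethoxyprop-1-en-1-yl]triphenylphosphonium tetrafluoroborate | CCO/C(C)=C\[P+](c1ccccc1)(c1ccccc1)c1ccccc1.F[B-](F)(F)F | intermediate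
9 | (2-ethoxyprop-2-en-1-ylidene)triphenylphosphorane | CCOC(=C)C=P(c1ccccc1)(c1ccccc1)c1ccccc1 | intermediate (not isolated)
10 | (2E)-2-ethoxy-1-(triphenylphosphoranylidene)pentacos-2-en-6-one, drawn in the geometry that cyclises (the allylic ylide is configurationally labile) | CCCCCCCCCCCCCCCCCCCC(=O)CC/C=C(/OCC)C=P(c1ccccc1)(c1ccccc1)c1ccccc1 | intermediate (not isolated)
11 | 3-ethoxy-1-nonadecylcyclohexa-1,3-diene | CCOC1=CCCC(CCCCCCCCCCCCCCCCCCC)=C1 | intermediate
12 | 3-nonadecylcyclohex-2-en-1-one | CCCCCCCCCCCCCCCCCCCC1=CC(=O)CCC1 | target

**Step count**
Total steps: 5. Longest linear sequence: 4 steps (steps 1, 2, 4, 5); step 3 is a one-step branch that joins at step 4.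

**Steps most likely to fail**

Step 4. The vinyl ketone may oligomerise anionically under the ylide or the first-formed enolate, and the ylide may attack through its phosphorus-bearing carbon or at the carbonyl. The fallback sets out from 6 and comes back at 12, making the same two ring bonds one at a time. Me3SiI followed by ethylene glycol should convert 6 into 2-(2-iodoethyl)-2-nonadecyl-1,3-dioxolane F1. The dianion of dimethyl (2-oxopropyl)phosphonate (NaH, then n-BuLi, THF, 0 °C) would be alkylated at its terminal carbon by F1 to give dimethyl [5-(2-nonadecyl-1,3-dioxolan-2-yl)-2-oxopentyl]phosphonate F2. Aqueous HCl in acetone should free dimethyl (2,6-dioxopentacosyl)phosphonate F3. Intramolecular Horner–Wadsworth–Emmons olefination (K2CO3, 18-crown-6, toluene, 80 °C) would then close the ring to 12 with the same regiocontrol.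

Step 2. The released N,O-dimethylhydroxylamine may add in conjugate fashion to the new enone during the quench, and the vinyl ketone may polymerise on concentration. The fallback sets out from 3 and comes back at 6. LiAlH4 (THF, −78 to 0 °C) should reduce 3 to icosanal F4. CH2=CHMgBr (THF, −78 °C) would add to give racemic docos-1-en-3-ol F5, which can be stored. Dess–Martin periodinane (CH2Cl2, NaHCO3) would oxidise F5 to 6 immediately before step 4.

Step 3. Ethylation may occur at carbon instead of oxygen, and the moisture-sensitive enol ether salt may hydrolyse back to the acetonylphosphonium salt on handling. The fallback sets out from 2 and comes back at 12; it avoids phosphorus and closes the ring through a β-keto ester. The acyl imidazolide 2 (from 1 and CDI as in step 1) would be treated with KO2CCH2CO2Et and MgCl2 in THF to give ethyl 3-oxodocosanoate F6 by decarboxylative Claisen acylation. Michael addition of F6 to but-3-en-2-one (catalytic NaOEt, EtOH) and aldol condensation on heating, the methyl ketone carbon attacking the chain-bearing ketone, should give racemic ethyl 2-nonadecyl-4-oxocyclohex-2-ene-1-carboxylate F7. KOH in aqueous EtOH at reflux, then acidification and heating, would remove the ester by saponification and decarboxylation to give 12.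

**Further compounds**
F1 | step 4 | 2-(2-iodoethyl)-2-nonadecyl-1,3-dioxolane | CCCCCCCCCCCCCCCCCCCC1(CCI)OCCO1
F2 | step 4 | dimethyl [5-(2-nonadecyl-1,3-dioxolan-2-yl)-2-oxopentyl]phosphonate | COP(=O)(OC)CC(=O)CCCC1(CCCCCCCCCCCCCCCCCCC)OCCO1
F3 | step 4 | dimethyl (2,6-dioxopentacosyl)phosphonate | COP(=O)(OC)CC(=O)CCCC(=O)CCCCCCCCCCCCCCCCCCC
F4 | step 2 | icosanal | CCCCCCCCCCCCCCCCCCCC=O
F5 | step 2 | docos-1-en-3-ol (racemic) | CCCCCCCCCCCCCCCCCCCC(O)C=C
F6 | step 3 | ethyl 3-oxodocosanoate | CCCCCCCCCCCCCCCCCCCC(=O)CC(=O)OCC
F7 | step 3 | ethyl 2-nonadecyl-4-oxocyclohex-2-ene-1-carboxylate (racemic) | CCOC(=O)C1CCC(=O)C=C1CCCCCCCCCCCCCCCCCCC
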